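**Retrosynthetic overview**
- Feature: in ring B (b1 = oxirane carbon bearing carbinol C11, b2 = oxirane CH, b3 and b6 = CHOH, b4=b5 alkene with CH2OH on b4) the two hydroxyls are cis to each other and anti to the oxirane. This is the reduced form of a peroxide bridge across b3 and b6 of a para-disubstituted benzene 1,2-oxide.
- Key disconnection: the b3–O and b6–O bonds, made by singlet-oxygen [4+2] addition to the b3=b4–b5=b6 diene of the arene oxide, with C11 choosing between the two interconverting oxide epimers; thiourea then opens the O–O bond.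
- The arene oxide comes from a cyclohexa-1,4-diene (cobalt-catalysed [4+2] of a 2-substituted butadiene with a propargyl ether), through asymmetric propynylation, hydroxyl-directed epoxidation, bromination and twofold dehydrobromination.
- The diene C7=C8–C9(Me)=C10 is cut at C8–C9 (Suzuki–Miyaura): a ring B (Z)-vinyl iodide (from the propynyl group by trans-hydroalumination) plus a ring A (E)-alkenylboronate (from geranyl acetate by epoxidation and radical cyclisation).
- Ring order: ring B carbocycle (step 3), oxirane (step 6), peroxide bridge (step 10, opened in step 11); ring A (step 16); the fragments are joined in step 21.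

Key step: step 10

Remark on the chemistry: the arene oxide formed in step 9, its oxepin and its ring-epimeric oxide are valence tautomers that interconvert far faster than any step is run, so only C11 is configurationally fixed in this material. It is drawn and numbered as the oxide that the elimination forms directly. The oxepin and the ring epimer are entered at step 10 as compounds that arise from it in the flask and return through it.

**Step 1**
Reactants: 1 2-methyl-2-vinyloxirane (isoprene monoxide, racemic)
Product: 2 2-methylidenebut-3-en-1-ol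
Conditions: LiN(iPr)2, Et2O, 0 °C to rt; H2O
Reagents that add atoms: none
Why: Base-promoted epoxide-to-allylic-alcohol isomerisation (β-elimination), in which the hindered amide removes a methyl proton and the oxirane opens at the quaternary carbon, destroying the only stereocentre and leaving the 2-substituted diene.

**Step 2**
Reactants: 2 2-methylidenebut-3-en-1-ol
Product: 3 tert-butyl[(2-methylidenebut-3-en-1-yl)oxy]diphenylsilane
Conditions: t-BuPh2SiCl, imidazole, CH2Cl2, 0 °C to rt
Reagents that add atoms: tert-butyl(chloro)diphenylsilane, CC(C)(C)[Si](Cl)(c1ccccc1)c1ccccc1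
Why: Standard silylation of a primary allylic alcohol, giving a non-volatile diene whose silyl ether should last until the final fluoride treatment.

**Step 3**
Reactants: 3 tert-butyl[(2-methylidenebut-3-en-1-yl)oxy]diphenylsilane; 4 trimethyl(prop-2-yn-1-yloxy)silane
Product: 6 [4-({[tert-butyl(diphenyl)silyl]oxy}methyl)cyclohexa-1,4-dien-1-yl]methanol, via cycloadduct trimethylsilyl ether 5 (not isolated)
Conditions: CoBr2(dppe) (10 mol%), Zn, ZnI2, CH2Cl2, rt; then K2CO3 (cat.), MeOH
Reagents that add atoms: none
Why: Cobalt-catalysed neutral [4+2] cycloaddition (Diels–Alder type) of an unactivated terminal alkyne with a 2-substituted diene, for which the dppe-ligated low-valent cobalt catalyst gives the 1,4-disubstituted cyclohexa-1,4-diene, closes the ring B carbocycle with b1 and b4 carrying their one-carbon substituents; methanolysis then removes only the trimethylsilyl ether.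

**Step 4**
Reactants: 6 dienyl methanol
Product: 7 4-({[tert-butyl(diphenyl)silyl]oxy}methyl)cyclohexa-1,4-diene-1-carbaldehyde
Conditions: Dess–Martin periodinane, NaHCO3, CH2Cl2, 0 °C
Reagents that add atoms: none
Why: Dess–Martin oxidation of the allylic alcohol under buffered, non-dehydrogenating conditions, which should leave the oxidation-prone 1,4-diene unaromatised.

**Step 5**
Reactants: 7 dienal; 8 propyne
Product: 10 (1R)-1-[4-({[tert-butyl(diphenyl)silyl]oxy}methyl)cyclohexa-1,4-dien-1-yl]but-2-yn-1-ol, via ethyl(prop-1-yn-1-yl)zinc 9 (not isolated)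
Conditions: Et2Zn, Cy2NH (5 mol%), Et2O, rt; then (S)-BINOL (40 mol%), Ti(OiPr)4 (50 mol%), rt
Reagents that add atoms: none
Why: BINOL–titanium-catalysed enantioselective alkynylzinc addition to an enal, in which the (S)-BINOL complex should deliver the propynyl group to the Si face and so set C11 with the geometry of the target (R at this stage); any minor enantiomer is left behind in step 6.

**Step 6**
Reactants: 10 (R)-dienyl propynyl carbinol
Product: 11 erythro epoxy alcohol (b1–b2 oxirane, C11 S)
Conditions: Ti(OiPr)4 (10 mol%), L-(+)-diisopropyl tartrate (12 mol%), t-BuOOH, 4 Å molecular sieves, CH2Cl2, −20 °C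
Reagents that add atoms: tert-butyl hydroperoxide, CC(C)(C)OO
Why: Sharpless asymmetric epoxidation, in which the titanium–tartrate complex binds the C11 alkoxide and so epoxidises only the b1=b2 alkene (not the b4=b5 alkene or the alkyne); with L-(+)-tartrate the (R)-carbinol is the fast, matched enantiomer and gives the erythro epoxy alcohol, so the enantiomeric purity at C11 rises, while b1 and b2 are set here only provisionally and are fixed for good in step 10.

**Step 7**
Reactants: 11 erythro epoxy alcohol
Product: 12 C11 triethylsilyl ether of 11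
Conditions: Et3SiCl, imidazole, DMAP (cat.), CH2Cl2, rt
Reagents that add atoms: chlorotriethylsilane, CC[Si](Cl)(CC)CC
Why: Silylation of the secondary alcohol blocks Payne-type chemistry in the later base step and installs the group at C11 that should bias step 10.

**Step 8**
Reactants: 12 epoxy triethylsilyl ether
Product: 13 trans-b4,b5-dibromide of 12
Conditions: Br2 (1.0 equiv), CH2Cl2, −78 °C
Reagents that add atoms: bromine, BrBr
Why: Electrophilic anti addition of bromine, in which the trisubstituted b4=b5 alkene reacts far faster than the alkyne and trans-diaxial opening of the bromonium ion gives a trans-dibromide (the b4 and b5 centres are temporary, and either trans isomer serves).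

**Step 9**
Reactants: 13 trans-dibromide
Product: 15 C11-silylated para-disubstituted benzene 1,2-oxide, via allylic bromide 14 (not isolated)
Conditions: DBU (4 equiv), THF, 0 °C to rt; filtration through basic Al2O3
Reagents that add atoms: none
Why: Twofold E2 dehydrobromination, the classical route from 4,5-dibromo-1,2-epoxycyclohexanes to benzene oxides, removes HBr across b3/b4 and then b5/b6 without acid and gives the b3=b4–b5=b6 diene; once this diene exists the oxirane configuration is no longer held, through the valence tautomerism taken up in step 10.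

**Step 10**
Reactants: 15 C11-silylated benzene 1,2-oxide; 18 oxygen
Product: 19 anti epoxy endoperoxide (peroxide bridge b3–O–O–b6), via oxepin 16 (not isolated), via ring-epimeric oxide 17 (not isolated)
Conditions: O2, 5,10,15,20-tetraphenylporphyrin (cat.), CH2Cl2, −30 °C, visible light
Reagents that add atoms: none
Why: Proposed new method: sensitised singlet oxygen adds in a concerted suprafacial [4+2] cycloaddition to the s-cis diene b3=b4–b5=b6 of oxide 15, while 15 opens by 6π electrocyclic ring opening to oxepin 16 and 16 recloses on either face to 15 or to ring epimer 17 much faster than either oxide is trapped (Curtin–Hammett regime), so that the material held as 16 and 17 flows back through 16 into 15 and is consumed there. The closest known reaction type is the anti-selective photooxygenation of benzene oxide and of benzene oxides substituted on the oxirane carbon; draining an epimerising oxide pair through one member under the control of an exocyclic carbinol stereocentre is without precedent. The one ring closed is the 2,3-dioxabicyclo[2.2.2]octene, closed by cycloaddition with both C–O bonds formed in one event. b3 and b6 are set cis to each other by the suprafacial addition and anti to the oxirane because the oxirane oxygen shields its own face sterically and by lone-pair repulsion; b1 and b2, labile until now, become fixed because the cycloaddition consumes the diene needed for epimerisation. The selectivity required is faster trapping of 15 than of 17, and it rests on C11: in 15 the C11–H can face b6–H, the bulky triethylsilyloxy group lies over the exo face of the oxirane and the slim propynyl points away on the attack face, whereas in 17 either the silyloxy group must sit on the attack face or a non-hydrogen group must press against b6–H as b6 pyramidalises; this bias is reasoned, not proven.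

**Step 11**
Reactants: 19 anti epoxy endoperoxide
Product: 20 epoxy cis-1,4-diol (b3–OH and b6–OH anti to the oxirane)
Conditions: thiourea, MeOH/H2O, 0 °C to rt
Reagents that add atoms: none
Why: Thiourea reduction of a bicyclic endoperoxide cleaves only the O–O bond, so both C–O bonds and the cis relationship of the hydroxyls are retained while the oxirane, alkyne and silyl ethers stay untouched.

**Step 12**
Reactants: 20 epoxy cis-diol
Product: 21 b3,b6-bis(tert-butyldimethylsilyl) ether of 20
Conditions: t-BuMe2SiOTf, 2,6-lutidine, CH2Cl2, −78 to 0 °C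
Reagents that add atoms: tert-butyldimethylsilyl trifluoromethanesulfonate, CC(C)(C)[Si](C)(C)OS(=O)(=O)C(F)(F)F
Why: Silyl triflate silylation is strong enough for the hindered b6 hydroxyl and removes the two oxirane-flanking hydroxyls from the hydride chemistry of step 14.

**Step 13**
Reactants: 21 fully silylated epoxy diol
Product: 22 C11 alcohol (triethylsilyl group removed)
Conditions: pyridinium p-toluenesulfonate (cat.), MeOH/CH2Cl2, 0 °C
Reagents that add atoms: none
Why: Selective acid-catalysed methanolysis, since a triethylsilyl ether solvolyses far faster than tert-butyldimethylsilyl and tert-butyldiphenylsilyl ethers and the oxirane, flanked by oxygen-bearing carbons, should resist this weak acid.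

**Step 14**
Reactants: 22 propargylic alcohol
Product: 24 (Z)-vinyl iodide (iodine on C9, cis to C11), via cyclic alkenylalanate 23 (not isolated)
Conditions: NaAlH2(OCH2CH2OMe)2, THF, −20 to 0 °C; EtOAc; then I2, −78 °C
Reagents that add atoms: iodine, II
Why: Hydroxyl-directed trans-hydroalumination of a propargylic alcohol followed by iodinolysis with retention, in which the C11 alkoxyaluminate delivers hydride to C10 and aluminium to C9 within a five-membered chelate, so iodine ends on C9 cis to C11 as the trisubstituted alkene of the target requires.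

**Step 15**
Reactants: 25 geranyl acetate
Product: 26 (2E)-5-[(2R)-3,3-dimethyloxiran-2-yl]-3-methylpent-2-en-1-yl acetate
Conditions: 1,2:4,5-di-O-isopropylidene-β-D-erythro-2,3-hexodiulo-2,6-pyranose (Shi ketone, 30 mol%), KHSO5 (Oxone), K2CO3, Bu4NHSO4, MeCN/CH2(OMe)2/aq. buffer, 0 °C
Reagents that add atoms: potassium peroxymonosulfate, [K+].[O-]S(=O)(=O)OO
Why: Shi asymmetric epoxidation, in which the chiral dioxirane attacks the electron-rich terminal alkene in preference to the one deactivated by the allylic acetate and, through the spiro transition state of the D-fructose-derived ketone, should give the (R)-epoxide that becomes the ring A carbinol centre.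

**Step 16**
Reactants: 26 (R)-epoxygeranyl acetate
Product: 27 [(1S,3R)-3-hydroxy-2,2-dimethyl-6-methylidenecyclohexyl]methyl acetate
Conditions: Cp2TiCl2 (2.2 equiv), Mn, THF, rt; aq. HCl
Reagents that add atoms: none
Why: Reductive epoxide opening by trivalent titanium, 6-endo radical cyclisation and β-hydride elimination to the exocyclic alkene form ring A; the carbinol C–O bond is untouched and a chair transition state with the titanoxy and acetoxymethyl groups equatorial sets the ring CH cis to the hydroxyl.

**Step 17**
Reactants: 27 hydroxy acetate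
Product: 28 [(1S,3R)-2,2-dimethyl-6-methylidene-3-(triethylsilyloxy)cyclohexyl]methyl acetate
Conditions: Et3SiOTf, 2,6-lutidine, CH2Cl2, −78 °C
Reagents that add atoms: triethylsilyl trifluoromethanesulfonate, CC[Si](CC)(CC)OS(=O)(=O)C(F)(F)F
Why: Silyl triflate silylation of the hindered neopentylic secondary alcohol with a group that fluoride removes easily at the end.

**Step 18**
Reactants: 28 silylated acetate
Product: 29 [(1S,3R)-2,2-dimethyl-6-methylidene-3-(triethylsilyloxy)cyclohexyl]methanol
Conditions: K2CO3 (cat.), MeOH, 0 °C to rt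
Reagents that add atoms: none
Why: Base-catalysed transesterification removes the acetate while the hindered secondary triethylsilyl ether should survive.

**Step 19**
Reactants: 29 primary alcohol
Product: 30 (1S,3R)-2,2-dimethyl-6-methylidene-3-(triethylsilyloxy)cyclohexane-1-carbaldehyde
Conditions: Dess–Martin periodinane, NaHCO3, CH2Cl2, 0 °C
Reagents that add atoms: none
Why: Dess–Martin oxidation under buffered conditions, with the β,γ-unsaturated aldehyde used at once so that its α-stereocentre is not epimerised and the exocyclic alkene does not move into conjugation.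

**Step 20**
Reactants: 30 aldehyde
Product: 31 2-{(E)-2-[(1S,3R)-2,2-dimethyl-6-methylidene-3-(triethylsilyloxy)cyclohexyl]ethenyl}-4,4,5,5-tetramethyl-1,3,2-dioxaborolane
Conditions: Cl2CHB(pin), CrCl2, LiI, THF, rt
Reagents that add atoms: 2-(dichloromethyl)-4,4,5,5-tetramethyl-1,3,2-dioxaborolane, ClC(Cl)B1OC(C)(C)C(C)(C)O1
Why: Takai–Utimoto borylolefination, in which the geminal dichromium reagent formed from the dichloromethylboronate adds to the aldehyde and eliminates to the (E)-alkenylboronate under non-basic conditions that spare the epimerisable ring stereocentre.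

**Step 21**
Reactants: 24 (Z)-vinyl iodide; 31 (E)-alkenylboronate
Product: 32 tetrasilylated target (C8–C9 bond formed)
Conditions: Pd(dppf)Cl2 (5 mol%), K3PO4, THF/H2O, rt
Reagents that add atoms: none
Why: Suzuki–Miyaura coupling, in which oxidative addition and transmetalation both proceed with retention so that the (Z)-C9=C10 and (E)-C7=C8 geometries pass into the diene, while mild aqueous phosphate should leave the oxirane, silyl ethers and free C11 hydroxyl intact.

**Step 22**
Reactants: 32 tetrasilylated target
Product: 33 CNP0357844.1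
Conditions: Bu4NF, AcOH (1:1), THF, 0 °C to rt
Reagents that add atoms: none
Why: Fluoride-mediated cleavage of all four silyl ethers, buffered with acetic acid so that neither alkoxide-driven epoxide migration nor acid ionisation of the dienylic C11 carbinol is invited.

**Compound list**
1 | 2-methyl-2-vinyloxirane (isoprene monoxide, racemic) | CC1(C=C)CO1 | starting material
2 | 2-methylidenebut-3-en-1-ol | OCC(=C)C=C | intermediate
3 | tert-butyl[(2-methylidenebut-3-en-1-yl)oxy]diphenylsilane | C=CC(=C)CO[Si](c1ccccc1)(c1ccccc1)C(C)(C)C | intermediate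
4 | trimethyl(prop-2-yn-1-yloxy)silane | C#CCO[Si](C)(C)C | starting material
5 | tert-butyl[(4-{[(trimethylsilyl)oxy]methyl}cyclohexa-1,4-dien-1-yl)methoxy]diphenylsilane (not isolated) | C[Si](C)(C)OCC1=CCC(CO[Si](c2ccccc2)(c2ccccc2)C(C)(C)C)=CC1 | intermediate
6 | [4-({[tert-butyl(diphenyl)silyl]oxy}methyl)cyclohexa-1,4-dien-1-yl]methanol | OCC1=CCC(CO[Si](c2ccccc2)(c2ccccc2)C(C)(C)C)=CC1 | intermediate
7 | 4-({[tert-butyl(diphenyl)silyl]oxy}methyl)cyclohexa-1,4-diene-1-carbaldehyde | O=CC1=CCC(CO[Si](c2ccccc2)(c2ccccc2)C(C)(C)C)=CC1 | intermediate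
8 | propyne | CC#C | starting material
9 | ethyl(prop-1-yn-1-yl)zinc (not isolated) | CC[Zn]C#CC | intermediate
10 | (1R)-1-[4-({[tert-butyl(diphenyl)silyl]oxy}methyl)cyclohexa-1,4-dien-1-yl]but-2-yn-1-ol | CC#C[C@H](O)C1=CCC(CO[Si](c2ccccc2)(c2ccccc2)C(C)(C)C)=CC1 | intermediate
11 | erythro epoxy alcohol: b1–b2 oxirane of 10 (7-oxabicyclo[4.1.0]hept-3-ene), C11 S, oxirane on the ring face it has in the target | CC#C[C@H](O)[C@]12O[C@H]1CC(CO[Si](c3ccccc3)(c3ccccc3)C(C)(C)C)=CC2 | intermediate
12 | C11 triethylsilyl ether of 11 | CC#C[C@H](O[Si](CC)(CC)CC)[C@]12O[C@H]1CC(CO[Si](c3ccccc3)(c3ccccc3)C(C)(C)C)=CC2 | intermediate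
13 | trans-b4,b5-dibromide of 12 (b4–Br syn, b5–Br anti to the oxirane oxygen as drawn) | CC#C[C@H](O[Si](CC)(CC)CC)[C@]12O[C@H]1C[C@](Br)(CO[Si](c3ccccc3)(c3ccccc3)C(C)(C)C)[C@H](Br)C2 | intermediate
14 | allylic bromide after the first elimination (b3=b4 alkene, b5–Br; not isolated) | CC#C[C@H](O[Si](CC)(CC)CC)[C@]12O[C@H]1C=C(CO[Si](c3ccccc3)(c3ccccc3)C(C)(C)C)[C@H](Br)C2 | intermediate
15 | benzene 1,2-oxide: b1–b2 oxirane, b3=b4–b5=b6 diene, b1 bearing (1S)-1-(triethylsilyloxy)but-2-ynyl, b4 bearing CH2OSi(t-Bu)Ph2, oxirane face as in the target | CC#C[C@H](O[Si](CC)(CC)CC)[C@]12O[C@H]1C=C(CO[Si](c3ccccc3)(c3ccccc3)C(C)(C)C)C=C2 | intermediate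
16 | 2,5-disubstituted oxepin, valence tautomer of 15 and 17 (not isolated) | CC#C[C@H](O[Si](CC)(CC)CC)C1=CC=C(CO[Si](c2ccccc2)(c2ccccc2)C(C)(C)C)C=CO1 | intermediate
17 | ring-epimeric benzene 1,2-oxide (oxirane on the opposite face, same C11; not isolated) | CC#C[C@H](O[Si](CC)(CC)CC)[C@@]12O[C@@H]1C=C(CO[Si](c3ccccc3)(c3ccccc3)C(C)(C)C)C=C2 | intermediate
18 | oxygen | O=O | starting material
19 | anti epoxy endoperoxide: peroxide bridge across b3 and b6, anti to the b1–b2 oxirane, b4=b5 alkene | CC#C[C@H](O[Si](CC)(CC)CC)[C@]12O[C@H]1[C@@H]3OO[C@H]2C=C3CO[Si](c4ccccc4)(c4ccccc4)C(C)(C)C | intermediate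
20 | epoxy cis-1,4-diol: b3–OH and b6–OH cis to each other, anti to the oxirane | CC#C[C@H](O[Si](CC)(CC)CC)[C@]12O[C@H]1[C@H](O)C(CO[Si](c3ccccc3)(c3ccccc3)C(C)(C)C)=C[C@@H]2O | intermediate
21 | b3,b6-bis(tert-butyldimethylsilyl) ether of 20 | CC#C[C@H](O[Si](CC)(CC)CC)[C@]12O[C@H]1[C@H](O[Si](C)(C)C(C)(C)C)C(CO[Si](c3ccccc3)(c3ccccc3)C(C)(C)C)=C[C@@H]2O[Si](C)(C)C(C)(C)C | intermediate
22 | C11 alcohol (S) of 21 | CC#C[C@H](O)[C@]12O[C@H]1[C@H](O[Si](C)(C)C(C)(C)C)C(CO[Si](c3ccccc3)(c3ccccc3)C(C)(C)C)=C[C@@H]2O[Si](C)(C)C(C)(C)C | intermediate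
23 | sodium cyclic alkenylalanate (five-membered O–Al–C9=C10–C11 chelate, two 2-methoxyethoxy groups on aluminium; not isolated) | [Na+].CC1=C[C@H](O[Al-]1(OCCOC)OCCOC)[C@]23O[C@H]2[C@H](O[Si](C)(C)C(C)(C)C)C(CO[Si](c4ccccc4)(c4ccccc4)C(C)(C)C)=C[C@@H]3O[Si](C)(C)C(C)(C)C | intermediate
24 | (Z)-vinyl iodide: C11(OH)–C10H=C9(I)CH3, iodine cis to C11 | C/C(I)=C/[C@H](O)[C@]12O[C@H]1[C@H](O[Si](C)(C)C(C)(C)C)C(CO[Si](c3ccccc3)(c3ccccc3)C(C)(C)C)=C[C@@H]2O[Si](C)(C)C(C)(C)C | intermediate
25 | geranyl acetate | CC(=O)OC/C=C(\C)CCC=C(C)C | starting material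
26 | (2E)-5-[(2R)-3,3-dimethyloxiran-2-yl]-3-methylpent-2-en-1-yl acetate | CC(=O)OC/C=C(\C)CC[C@H]1OC1(C)C | intermediate
27 | [(1S,3R)-3-hydroxy-2,2-dimethyl-6-methylidenecyclohexyl]methyl acetate | C=C1CC[C@@H](O)C(C)(C)[C@H]1COC(C)=O | intermediate
28 | [(1S,3R)-2,2-dimethyl-6-methylidene-3-(triethylsilyloxy)cyclohexyl]methyl acetate | C=C1CC[C@@H](O[Si](CC)(CC)CC)C(C)(C)[C@H]1COC(C)=O | intermediate
29 | [(1S,3R)-2,2-dimethyl-6-methylidene-3-(triethylsilyloxy)cyclohexyl]methanol | C=C1CC[C@@H](O[Si](CC)(CC)CC)C(C)(C)[C@H]1CO | intermediate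
30 | (1S,3R)-2,2-dimethyl-6-methylidene-3-(triethylsilyloxy)cyclohexane-1-carbaldehyde | C=C1CC[C@@H](O[Si](CC)(CC)CC)C(C)(C)[C@H]1C=O | intermediate
31 | 2-{(E)-2-[(1S,3R)-2,2-dimethyl-6-methylidene-3-(triethylsilyloxy)cyclohexyl]ethenyl}-4,4,5,5-tetramethyl-1,3,2-dioxaborolane | C=C1CC[C@@H](O[Si](CC)(CC)CC)C(C)(C)[C@H]1/C=C/B1OC(C)(C)C(C)(C)O1 | intermediate
32 | tetrasilylated target (ring A O–SiEt3; b3 and b6 O–Si(t-Bu)Me2; CH2O–Si(t-Bu)Ph2; C11–OH free) | C=C1CC[C@@H](O[Si](CC)(CC)CC)C(C)(C)[C@H]1/C=C/C(C)=C\[C@H](O)[C@]12O[C@H]1[C@H](O[Si](C)(C)C(C)(C)C)C(CO[Si](c3ccccc3)(c3ccccc3)C(C)(C)C)=C[C@@H]2O[Si](C)(C)C(C)(C)C | intermediate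
33 | CNP0357844.1 | C=C1CC[C@@H](O)C(C)(C)[C@H]1/C=C/C(C)=C\[C@H](O)[C@]12O[C@H]1[C@H](O)C(CO)=C[C@@H]2O | target

**Step count**
Total: 22 steps. Longest linear sequence: 16 steps (steps 1–14, 21, 22); the ring A branch is steps 15–20.

**Steps most likely to fail**

1. Step 10 (proposed new method). What may go wrong: the equilibrating mixture is drained through the ring-epimeric oxide 17 instead of 15, so that the peroxide bridge and oxirane are laid down with the wrong sense relative to C11. The fallback uses known chemistry only: the mirror-image carbinol series, in which the photooxygenation serves merely as the established anti-selective addition of singlet oxygen to a benzene oxide, and a reagent-controlled correction of C11 afterwards. It sets out from aldehyde 7 and comes back at alcohol 22. Alkynylation of 7 as in step 5 but with (R)-BINOL gives (S)-carbinol F1. Sharpless epoxidation with D-(−)-diisopropyl tartrate gives mirror-image epoxy alcohol F2, and silylation gives triethylsilyl ether F3. Bromination gives dibromide F4, and DBU, by way of allylic bromide F5, gives mirror-image arene oxide F6 in equilibrium with oxepin F7 and ring-epimeric oxide F8. By mirror symmetry the photooxygenation now drains through F8 and gives 11-epi-endoperoxide F9, whose ring B is that of the target. Thiourea gives 11-epi-diol F10, t-BuMe2SiOTf gives 11-epi-bis(silyl ether) F11, and pyridinium p-toluenesulfonate in methanol gives 11-epi-alcohol F12. Dess–Martin oxidation gives ynone F13, and Corey–Bakshi–Shibata reduction with (R)-2-methyl-CBS-oxazaborolidine and catecholborane (propynyl as the small group, the fully substituted oxirane carbon as the large one) returns 22.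

2. Step 14. What may go wrong: the C11 alkoxyaluminate delivers hydride to the neighbouring oxirane (reductive epoxide opening) in competition with hydroalumination of the alkyne. The fallback avoids hydride; it sets out from 22 and comes back at 24. Ruthenium-catalysed trans-hydrosilylation with [Cp*Ru(MeCN)3]PF6 and BnMe2SiH in CH2Cl2 places silicon on the alkyne carbon distal to the free hydroxyl and trans to the new C–H, giving (Z)-alkenylsilane F14. Iododesilylation with N-iodosuccinimide in (CF3)2CHOH buffered with 2,6-lutidine replaces silicon by iodine with retention and gives 24.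

3. Step 22. What may go wrong: during the fourfold desilylation of the finished skeleton, alkoxides flanking the oxirane trigger Payne-type epoxide migration, or the dienylic C11 carbinol ionises. The fallback removes the silyl groups before the diene exists; it sets out from 24 and 31 and comes back at 33. Bu4NF/AcOH converts 24 into iodo tetraol F15 and HF·pyridine converts 31 into hydroxy boronate F16. The Suzuki–Miyaura coupling of F15 with F16 under the conditions of step 21 then becomes the last step and gives 33 directly.

**Further compounds**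
F1 | step 10 | (1S)-carbinol, enantiomer of 10 | CC#C[C@@H](O)C1=CCC(CO[Si](c2ccccc2)(c2ccccc2)C(C)(C)C)=CC1
F2 | step 10 | epoxy alcohol, enantiomer of 11 | CC#C[C@@H](O)[C@@]12O[C@@H]1CC(CO[Si](c3ccccc3)(c3ccccc3)C(C)(C)C)=CC2
F3 | step 10 | triethylsilyl ether, enantiomer of 12 | CC#C[C@@H](O[Si](CC)(CC)CC)[C@@]12O[C@@H]1CC(CO[Si](c3ccccc3)(c3ccccc3)C(C)(C)C)=CC2
F4 | step 10 | dibromide, enantiomer of 13 | CC#C[C@@H](O[Si](CC)(CC)CC)[C@@]12O[C@@H]1C[C@@](Br)(CO[Si](c3ccccc3)(c3ccccc3)C(C)(C)C)[C@@H](Br)C2
F5 | step 10 | allylic bromide, enantiomer of 14 | CC#C[C@@H](O[Si](CC)(CC)CC)[C@@]12O[C@@H]1C=C(CO[Si](c3ccccc3)(c3ccccc3)C(C)(C)C)[C@@H](Br)C2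
F6 | step 10 | arene oxide, enantiomer of 15 | CC#C[C@@H](O[Si](CC)(CC)CC)[C@@]12O[C@@H]1C=C(CO[Si](c3ccccc3)(c3ccccc3)C(C)(C)C)C=C2
F7 | step 10 | oxepin, enantiomer of 16 | CC#C[C@@H](O[Si](CC)(CC)CC)C1=CC=C(CO[Si](c2ccccc2)(c2ccccc2)C(C)(C)C)C=CO1
F8 | step 10 | ring-epimeric oxide, enantiomer of 17 | CC#C[C@@H](O[Si](CC)(CC)CC)[C@]12O[C@H]1C=C(CO[Si](c3ccccc3)(c3ccccc3)C(C)(C)C)C=C2
F9 | step 10 | 11-epi-endoperoxide, C11 epimer of 19 | CC#C[C@@H](O[Si](CC)(CC)CC)[C@]12O[C@H]1[C@@H]3OO[C@H]2C=C3CO[Si](c4ccccc4)(c4ccccc4)C(C)(C)C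
F10 | step 10 | 11-epi-diol, C11 epimer of 20 | CC#C[C@@H](O[Si](CC)(CC)CC)[C@]12O[C@H]1[C@H](O)C(CO[Si](c3ccccc3)(c3ccccc3)C(C)(C)C)=C[C@@H]2O
F11 | step 10 | 11-epi-bis(silyl ether), C11 epimer of 21 | CC#C[C@@H](O[Si](CC)(CC)CC)[C@]12O[C@H]1[C@H](O[Si](C)(C)C(C)(C)C)C(CO[Si](c3ccccc3)(c3ccccc3)C(C)(C)C)=C[C@@H]2O[Si](C)(C)C(C)(C)C
F12 | step 10 | 11-epi-alcohol, C11 epimer of 22 | CC#C[C@@H](O)[C@]12O[C@H]1[C@H](O[Si](C)(C)C(C)(C)C)C(CO[Si](c3ccccc3)(c3ccccc3)C(C)(C)C)=C[C@@H]2O[Si](C)(C)C(C)(C)C
F13 | step 10 | ynone (C11 ketone of 22) | CC#CC(=O)[C@]12O[C@H]1[C@H](O[Si](C)(C)C(C)(C)C)C(CO[Si](c3ccccc3)(c3ccccc3)C(C)(C)C)=C[C@@H]2O[Si](C)(C)C(C)(C)C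
F14 | step 14 | (Z)-alkenylsilane (benzyldimethylsilyl on C9, cis to C11) | C/C([Si](C)(C)Cc1ccccc1)=C/[C@H](O)[C@]12O[C@H]1[C@H](O[Si](C)(C)C(C)(C)C)C(CO[Si](c3ccccc3)(c3ccccc3)C(C)(C)C)=C[C@@H]2O[Si](C)(C)C(C)(C)C
F15 | step 22 | iodo tetraol (desilylated 24) | C/C(I)=C/[C@H](O)[C@]12O[C@H]1[C@H](O)C(CO)=C[C@@H]2O
F16 | step 22 | hydroxy boronate (desilylated 31) | C=C1CC[C@@H](O)C(C)(C)[C@H]1/C=C/B1OC(C)(C)C(C)(C)O1
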